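**Plan**

- Numbering: lactone O1–C2(=O)–C3–C4–C5; C6 is the ketone carbon on C3 and carries ring A (4-hydroxy-3-methoxyphenyl); C7 is the benzylic CH2 on C4 and carries ring B (3,4-dimethoxyphenyl).
- Enabling feature: C2 is a single carbonyl carbon between O1 and C3, and C3–C6(=O)–ring A is a hydrated aryl alkyne, so cutting O1–C2 and C2–C3 leaves carbon monoxide and the homopropargylic alcohol HO–C5–C4(C7–ring B)–C3≡C6–ring A.
- Cuts, in retrosynthetic order: C6=O (back to the C3=C6 arylidene), O1–C2 and C2–C3 (CO), C6–ring A (Sonogashira), C3≡C6 (aldehyde-to-alkyne homologation), C4–C5 (α-hydroxymethylation of 3-(3,4-dimethoxyphenyl)propanal).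
- Forward: the open chain C5–C4(C7)–C3≡C6–ring A is assembled first, the lactone (the only ring made) is closed by carbonylation, then C6 is raised to the ketone and the phenol is unmasked.
- Stereochemistry: C4 is set by enamine catalysis in step 1 and not touched again; C3 is set at the end by equilibration of the β-keto lactone to the trans (3S,4R) arrangement.

Key step: step 7

Remark: the (3S,4R) descriptors of the target correspond to the trans-3,4-disubstituted lactone; C3 lies between two carbonyl groups and is taken to be under thermodynamic control, so only C4 needs absolute stereocontrol.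

**Route**

Step 1
Reactants: 1 3-(3,4-dimethoxyphenyl)propanal; 2 formaldehyde
Product: 3 (S)-2-(3,4-dimethoxybenzyl)-3-hydroxypropanal
Conditions: (R)-α,α-diphenylprolinol trimethylsilyl ether (20 mol%), 37% aq. HCHO (3 equiv), pH 7 phosphate buffer, toluene, rt
Reagents that add atoms: formaldehyde (2), C=O
Why: Enamine-catalysed cross-aldol reaction (organocatalytic α-hydroxymethylation): the E-enamine of 1 with the (R)-configured diarylprolinol silyl ether has one face blocked by the diphenyl(silyloxy)methyl group, so formaldehyde should add to the open face and create C4 in the S-aldehyde configuration, which becomes 4R in the lactone, while the near-neutral buffer suppresses dehydration to the α-methylene aldehyde.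

Step 2
Reactants: 3 (S)-2-(3,4-dimethoxybenzyl)-3-hydroxypropanal
Product: 4 (S)-3-(tert-butyldimethylsilyloxy)-2-(3,4-dimethoxybenzyl)propanal
Conditions: TBSCl, imidazole, CH2Cl2, 0 °C
Reagents that add atoms: tert-butyldimethylsilyl chloride, CC(C)(C)[Si](C)(C)Cl
Why: Imidazole-promoted O-silylation of the primary hydroxyl, run on crude 3 without chromatography, should drain the hemiacetal oligomers of the hydroxy aldehyde into the monomeric silyl ether under conditions too mild to enolise the α-stereocentre.

Step 3
Reactants: 4 (S)-3-(tert-butyldimethylsilyloxy)-2-(3,4-dimethoxybenzyl)propanal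
Product: 5 (R)-tert-butyl{[2-(3,4-dimethoxybenzyl)but-3-yn-1-yl]oxy}dimethylsilane
Conditions: dimethyl (1-diazo-2-oxopropyl)phosphonate, K2CO3, MeOH, 0 °C to rt
Reagents that add atoms: dimethyl (1-diazo-2-oxopropyl)phosphonate (Ohira–Bestmann reagent), COP(=O)(OC)C(=[N+]=[N-])C(C)=O
Why: Ohira–Bestmann variant of the Seyferth–Gilbert homologation: methanolysis of the reagent gives the diazomethylphosphonate anion, which olefinates the aldehyde and, after loss of N2 and a 1,2-hydrogen shift, delivers the terminal alkyne (C3 from the aldehyde carbon, C6 from the reagent); α-branched β-silyloxy aldehydes are standard substrates and normally keep their configuration at this temperature (the descriptor changes from S to R only through the priority rules).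

Step 4
Reactants: 6 4-iodo-2-methoxyphenol
Product: 7 (4-iodo-2-methoxyphenoxy)triisopropylsilane
Conditions: TIPSCl, imidazole, DMF, rt
Reagents that add atoms: triisopropylsilyl chloride, CC(C)[Si](Cl)(C(C)C)C(C)C
Why: Standard silylation of a phenol; the TIPS group is chosen because an aryl TIPS ether resists the acidic methanolysis of step 6 and the alkoxide and perborate of step 8, yet is removed by fluoride in step 10.

Step 5
Reactants: 5 (R)-tert-butyl{[2-(3,4-dimethoxybenzyl)but-3-yn-1-yl]oxy}dimethylsilane; 7 (4-iodo-2-methoxyphenoxy)triisopropylsilane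
Product: 8 (R)-tert-butyl{[2-(3,4-dimethoxybenzyl)-4-(3-methoxy-4-triisopropylsilyloxyphenyl)but-3-yn-1-yl]oxy}dimethylsilane
Conditions: Pd(PPh3)2Cl2 (3 mol%), CuI (5 mol%), Et3N/THF, rt to 40 °C
Reagents that add atoms: none
Why: Sonogashira coupling: oxidative addition of the aryl iodide to zerovalent palladium, transmetallation from the copper acetylide and reductive elimination form the C6–ring A bond under conditions that leave both silyl ethers and the C4 stereocentre untouched.

Step 6
Reactants: 8 (R)-tert-butyl{[2-(3,4-dimethoxybenzyl)-4-(3-methoxy-4-triisopropylsilyloxyphenyl)but-3-yn-1-yl]oxy}dimethylsilane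
Product: 9 (R)-2-(3,4-dimethoxybenzyl)-4-[3-methoxy-4-(triisopropylsilyloxy)phenyl]but-3-yn-1-ol
Conditions: CSA (10 mol%), MeOH/CH2Cl2 1:1, 0 °C
Reagents that add atoms: none
Why: Acid-catalysed methanolysis of silyl ethers discriminates strongly on steric bulk and on the basicity of the ether oxygen, so the primary alkyl TBS ether should be cleaved while the hindered, weakly basic aryl TIPS ether survives.

Step 7
Reactants: 9 (R)-2-(3,4-dimethoxybenzyl)-4-[3-methoxy-4-(triisopropylsilyloxy)phenyl]but-3-yn-1-ol; 10 carbon monoxide
Product: 11 (R,E)-4-(3,4-dimethoxybenzyl)-3-[3-methoxy-4-(triisopropylsilyloxy)benzylidene]dihydrofuran-2(3H)-one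
Conditions: PdI2 (5 mol%), PBu3 (10 mol%), CO (7 atm), MeCN, 75 °C
Reagents that add atoms: carbon monoxide (10), [C-]#[O+]
Why: The C5 hydroxyl and CO form an alkoxycarbonyl ligand on divalent palladium (O1–C2 bond), this Pd–CO2R unit adds syn across the C3≡C6 triple bond with C2 bonding to C3 and palladium to C6 (C2–C3 bond), and protonolysis of the vinyl–palladium bond by the HI released in the first stage frees the lactone and returns PdI2. The closest known reaction type is the palladium-catalysed cyclocarbonylation of homopropargylic alcohols to α-methylene and α-alkylidene γ-butyrolactones, which includes internal alkynes. The lactone ring closes by intramolecular acylpalladation in the 5-exo-dig mode, the tether allowing C2 to reach only C3. No stereocentre is created: C4 is an sp3 spectator remote from the metal and keeps its R configuration, while the E geometry of C3=C6 follows from syn addition and retentive protonolysis, which place the C6 hydrogen cis to C2 and ring A trans to it. The step needs carbonylation to outrun 5-endo oxypalladation to a dihydrofuran; this is secured by the phosphine-ligated catalyst under CO pressure, where the alkoxycarbonyl complex forms before the alkyne is activated, and the aryl TIPS ether, the methyl ethers and ring B are inert to these neutral conditions.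

Step 8
Reactants: 11 (R,E)-4-(3,4-dimethoxybenzyl)-3-[3-methoxy-4-(triisopropylsilyloxy)benzylidene]dihydrofuran-2(3H)-one
Product: 13 (4R)-4-(3,4-dimethoxybenzyl)-3-{hydroxy[3-methoxy-4-(triisopropylsilyloxy)phenyl]methyl}dihydrofuran-2(3H)-one, via C6 pinacol boronate 12 (not isolated)
Conditions: CuCl (10 mol%), xantphos (10 mol%), NaOtBu (20 mol%), B2pin2 (1.2 equiv), MeOH (2 equiv), THF, rt; then NaBO3·4H2O, THF/H2O, rt
Reagents that add atoms: bis(pinacolato)diboron (boron held only in 12), CC1(C)OB(OC1(C)C)B1OC(C)(C)C(C)(C)O1; sodium perborate (oxygen of the C6 hydroxyl), [Na+].[O-]OB=O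
Why: Copper-catalysed conjugate borylation of an α,β-unsaturated ester followed by C–B oxidation: the phosphine-ligated copper–boryl species adds boron to the β-carbon C6, methanol protonates the copper enolate at C3, and perborate converts the benzylic C–B bond into C–OH with retention; the configurations formed at C3 and C6 (a mixture of epimers) need no control because step 9 erases C6 and equilibrates C3.

Step 9
Reactants: 13 (4R)-4-(3,4-dimethoxybenzyl)-3-{hydroxy[3-methoxy-4-(triisopropylsilyloxy)phenyl]methyl}dihydrofuran-2(3H)-one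
Product: 14 (3S,4R)-4-(3,4-dimethoxybenzyl)-3-[3-methoxy-4-(triisopropylsilyloxy)benzoyl]dihydrofuran-2(3H)-one
Conditions: Dess–Martin periodinane, CH2Cl2, 0 °C to rt
Reagents that add atoms: none
Why: Dess–Martin oxidation of the secondary benzylic alcohol gives the aryl ketone under near-neutral conditions, and C3, now flanked by the ketone and the lactone carbonyl, should equilibrate through its enol to the more stable trans arrangement with the aroyl group anti to the C4 benzyl group, which is the 3S,4R isomer.

Step 10
Reactants: 14 (3S,4R)-4-(3,4-dimethoxybenzyl)-3-[3-methoxy-4-(triisopropylsilyloxy)benzoyl]dihydrofuran-2(3H)-one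
Product: 15 (3S,4R)-4-(3,4-dimethoxybenzyl)-3-(4-hydroxy-3-methoxybenzoyl)dihydrofuran-2(3H)-one
Conditions: TBAF, AcOH (1:1), THF, 0 °C
Reagents that add atoms: none
Why: Fluoride-induced cleavage of the aryl silyl ether, buffered with acetic acid so that the acidic C3–H and the lactone are not exposed to unbuffered fluoride or phenoxide, should free the phenol without disturbing either stereocentre.

**Compound list**

1 | 3-(3,4-dimethoxyphenyl)propanal | O=CCCc1ccc(OC)c(OC)c1 | starting material
2 | formaldehyde (37% aqueous solution) | C=O | starting material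
3 | (S)-2-(3,4-dimethoxybenzyl)-3-hydroxypropanal | OC[C@H](Cc1ccc(OC)c(OC)c1)C=O | intermediate
4 | (S)-3-(tert-butyldimethylsilyloxy)-2-(3,4-dimethoxybenzyl)propanal | CC(C)(C)[Si](C)(C)OC[C@H](Cc1ccc(OC)c(OC)c1)C=O | intermediate
5 | (R)-tert-butyl{[2-(3,4-dimethoxybenzyl)but-3-yn-1-yl]oxy}dimethylsilane | CC(C)(C)[Si](C)(C)OC[C@H](Cc1ccc(OC)c(OC)c1)C#C | intermediate
6 | 4-iodo-2-methoxyphenol | COc1cc(I)ccc1O | starting material
7 | (4-iodo-2-methoxyphenoxy)triisopropylsilane | COc1cc(I)ccc1O[Si](C(C)C)(C(C)C)C(C)C | intermediate
8 | (R)-tert-butyl{[2-(3,4-dimethoxybenzyl)-4-(3-methoxy-4-triisopropylsilyloxyphenyl)but-3-yn-1-yl]oxy}dimethylsilane | CC(C)(C)[Si](C)(C)OC[C@H](Cc1ccc(OC)c(OC)c1)C#Cc1ccc(O[Si](C(C)C)(C(C)C)C(C)C)c(OC)c1 | intermediate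
9 | (R)-2-(3,4-dimethoxybenzyl)-4-[3-methoxy-4-(triisopropylsilyloxy)phenyl]but-3-yn-1-ol | OC[C@H](Cc1ccc(OC)c(OC)c1)C#Cc1ccc(O[Si](C(C)C)(C(C)C)C(C)C)c(OC)c1 | intermediate
10 | carbon monoxide | [C-]#[O+] | starting material
11 | (R,E)-4-(3,4-dimethoxybenzyl)-3-[3-methoxy-4-(triisopropylsilyloxy)benzylidene]dihydrofuran-2(3H)-one | COc1cc(/C=C2/C(=O)OC[C@@H]2Cc2ccc(OC)c(OC)c2)ccc1O[Si](C(C)C)(C(C)C)C(C)C | intermediate
12 | (4R)-4-(3,4-dimethoxybenzyl)-3-{[3-methoxy-4-(triisopropylsilyloxy)phenyl](4,4,5,5-tetramethyl-1,3,2-dioxaborolan-2-yl)methyl}dihydrofuran-2(3H)-one, mixture of C3 and C6 epimers, not isolated | COc1cc(C(B2OC(C)(C)C(C)(C)O2)C2C(=O)OC[C@@H]2Cc2ccc(OC)c(OC)c2)ccc1O[Si](C(C)C)(C(C)C)C(C)C | intermediate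
13 | (4R)-4-(3,4-dimethoxybenzyl)-3-{hydroxy[3-methoxy-4-(triisopropylsilyloxy)phenyl]methyl}dihydrofuran-2(3H)-one, mixture of C3 and C6 epimers | COc1cc(C(O)C2C(=O)OC[C@@H]2Cc2ccc(OC)c(OC)c2)ccc1O[Si](C(C)C)(C(C)C)C(C)C | intermediate
14 | (3S,4R)-4-(3,4-dimethoxybenzyl)-3-[3-methoxy-4-(triisopropylsilyloxy)benzoyl]dihydrofuran-2(3H)-one | COc1cc(C(=O)[C@H]2C(=O)OC[C@@H]2Cc2ccc(OC)c(OC)c2)ccc1O[Si](C(C)C)(C(C)C)C(C)C | intermediate
15 | (3S,4R)-4-(3,4-dimethoxybenzyl)-3-(4-hydroxy-3-methoxybenzoyl)dihydrofuran-2(3H)-one | COc1cc(C(=O)[C@H]2C(=O)OC[C@@H]2Cc2ccc(OC)c(OC)c2)ccc1O | target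

**Step count and risks**

Total step count: 10. Longest linear sequence: 9 steps (steps 1, 2, 3, 5, 6, 7, 8, 9, 10); step 4 is a one-step branch.

Steps most likely to fail:

Step 7. The disubstituted, electron-rich aryl alkyne may insert too slowly into the palladium–alkoxycarbonyl bond, so that 5-endo cycloisomerisation of the alkynol or decay of the catalyst to palladium metal takes over. The fallback separates ring closure from arylation and sets out from 5. Acid methanolysis (CSA, MeOH) should give (R)-2-(3,4-dimethoxybenzyl)but-3-yn-1-ol F1. The same PdI2/PBu3/CO cyclocarbonylation, now on a terminal alkyne, the best substrate class for this reaction, should give (R)-4-(3,4-dimethoxybenzyl)-3-methylenedihydrofuran-2(3H)-one F2. A Mizoroki–Heck arylation of the exocyclic methylene with aryl iodide 7 (Pd(OAc)2, P(o-tol)3, Et3N, MeCN, 80 °C) should then place ring A on C6 with E geometry through syn insertion and syn β-hydride elimination. This comes back to the route at 11.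

Step 8. Addition of the copper–boryl species to the hindered, trisubstituted and electron-rich arylidene lactone may stall, or the β-hydroxy lactone may revert by elimination during the basic oxidation. The fallback sets out from 11 and replaces hydroboration logic by oxidation followed by reductive removal of one oxygen. Dihydroxylation with catalytic OsO4 and NMO in acetone/water should give (4S)-4-(3,4-dimethoxybenzyl)-3-hydroxy-3-{hydroxy[3-methoxy-4-(triisopropylsilyloxy)phenyl]methyl}dihydrofuran-2(3H)-one F3. Its C4 descriptor differs from that of 11 only because C3 now outranks C5; the arrangement in space is unchanged, and the C3 and C6 configurations are inconsequential. Treatment with SmI2 in THF/HMPA with pivalic acid, the known α-deoxygenation of α-hydroxy esters, should cleave the C3–O bond next to the lactone carbonyl and leave the C6 hydroxyl. This comes back to the route at 13.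

Step 3. Carbonate in methanol may enolise the α-branched aldehyde or trigger β-elimination of the silyloxy group, eroding the enantiopurity set in step 1 or destroying the chain. The fallback sets out from 4 and avoids exposing the aldehyde to base by a Corey–Fuchs sequence. CBr4 and PPh3 in CH2Cl2 at 0 °C should give (R)-tert-butyl{[4,4-dibromo-2-(3,4-dimethoxybenzyl)but-3-en-1-yl]oxy}dimethylsilane F4. Two equivalents of n-BuLi in THF at −78 °C, followed by aqueous quench, should convert it into the terminal alkyne through bromine–lithium exchange and Fritsch–Buttenberg–Wiechell rearrangement. This comes back to the route at 5.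

Further compounds
F1 | step 7 | (R)-2-(3,4-dimethoxybenzyl)but-3-yn-1-ol | OC[C@H](Cc1ccc(OC)c(OC)c1)C#C
F2 | step 7 | (R)-4-(3,4-dimethoxybenzyl)-3-methylenedihydrofuran-2(3H)-one | C=C1C(=O)OC[C@@H]1Cc1ccc(OC)c(OC)c1
F3 | step 8 | (4S)-4-(3,4-dimethoxybenzyl)-3-hydroxy-3-{hydroxy[3-methoxy-4-(triisopropylsilyloxy)phenyl]methyl}dihydrofuran-2(3H)-one | COc1cc(C(O)C2(O)C(=O)OC[C@@H]2Cc2ccc(OC)c(OC)c2)ccc1O[Si](C(C)C)(C(C)C)C(C)C
F4 | step 3 | (R)-tert-butyl{[4,4-dibromo-2-(3,4-dimethoxybenzyl)but-3-en-1-yl]oxy}dimethylsilane | CC(C)(C)[Si](C)(C)OC[C@H](Cc1ccc(OC)c(OC)c1)C=C(Br)Br
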